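## The problem

The target consists of two 2,3-diaryl-2,3-dihydrobenzofurans. The upper one is joined through its sp3 carbon C3 to arene carbon C6' of the lower one and carries an (E)-4-hydroxystyryl group on C6; there are eight free phenols. There are four stereocentres, C2/C3 and C2'/C3', all S, and trans within each furan ring. The two pairs lie on different rings, meta to each other across the lower arene, so neither can steer the other and each half must be secured as a single enantiomer on its own. Within each pair trans is the thermodynamic arrangement, so one centre per ring is enough: C2 can fix C3 by base epimerisation, and C3' can fix C2' by reversible ionisation at C2'. The fragile parts are the electron-rich stilbene (acid, oxidants and hydrogenation are excluded), the benzylic aryl ethers C2–O1 and especially C2'–O1', whose 2,4-dioxygenated aryl group invites ionisation, and the resorcinol rings, which must stay protected until the end. The C3–C6' bond is an aryl–C(sp3) bond at a stereocentre next to a second one, which is awkward for cross-coupling. The enabling feature is the lower arene C3a'–C4'–C5'–C6'–C7'–C7a': it has oxygen on C4' and on C7a' (O1') on either side of C3a', hydrogen on C5' and C7', and the upper C3 on C6'. This is the pattern left by a 1,3-dioxygenated diene C7a'=C3a'–C4'=C5' and a two-carbon alkyne C6'≡C7', and the unsubstituted C7' can carry a removable ester that directs the regiochemistry.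

## Retrosynthesis

**33 from 32.** The seven O–CH3 bonds are cut last. Methyl ethers are chosen because the route uses organolithiums, hydrides, a rhodium carbene and a 130 °C cycloaddition; benzyl ethers would need hydrogenolysis, which the stilbene does not tolerate. The precursor 32 has the full skeleton and all four stereocentres; the forward reaction (BBr3) must cleave aryl methyl ethers without ionising the benzylic ethers.

**32 from 30.** The C7'–carboxyl bond is cut. The ester on C7' has no counterpart in the target and serves only to polarise the alkyne. It ends up ortho to O1' and para to the C4' hydroxyl, the most favourable position for protodecarboxylation. An allyl ester is preferred to a methyl ester: a benzoate flanked by two ortho substituents and conjugated to a para-phenoxide resists saponification, whereas an allyl ester is removed at the allyl carbon by Pd(PPh3)4.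

**30 from 27 and 18 (key disconnection).** The bonds C5'–C6' and C7'–C7a' are cut, which takes the lower arene apart into bis-silyl dienol ether 27 and ynoate 18. The neighbouring cut, C3–C6', would require coupling an aryl metal with a secondary benzylic electrophile at a stereocentre. Closing either furan ring after the union would put a stereogenic event into the largest intermediate. The chosen cut creates no stereocentre and divides the molecule into two halves of similar size, each holding one trans pair. The forward reaction must be regioselective, must aromatise, and must leave four benzylic stereocentres and a stilbene untouched.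

**27 from 25 from 24.** The two O–Si bonds and the C3–acetyl bond are cut. Diene 27 is the double silyl enol ether of acetyl lactone 25, which comes from C-acetylation of trans lactone 24. The lactone already contains O1'–C2', C2'–C3' and C3'–C3a' with the correct configuration, so the furan ring of the lower half is in place before the arene exists.

**24 from 22, 21, 19 and 20.** The lactone C5–O bond and the carbinol C–H bond are cut back to racemic keto ester 22. A transfer hydrogenation with dynamic kinetic resolution fixes C3' (lactone C4), and acid closure through the 2,4-dimethoxybenzylic cation sets C2' trans to it. Keto ester 22 comes from alkylation of deoxybenzoin 21 with methyl bromoacetate 9. Ketone 21 comes from palladium-catalysed α-arylation of acetophenone 19 with bromide 20; this is preferred to a Friedel–Crafts acylation because both rings are strongly activated and would compete.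

**18 from 16, 15 and 14.** The ester C–C bond and the alkyne are cut back to aldehyde 15 by way of dibromoalkene 16 (one-carbon homologation, then acylation of the acetylide). Aldehyde 15 comes from trans ester 14 by partial reduction. No stereocentre is touched.

**14 from 13 from 12.** The C2–C3 bond of the upper furan is cut. Intramolecular insertion of the rhodium carbene from aryldiazoacetate 12 into the benzylic C–H bond of its 4-methoxybenzyl ether sets C2 under catalyst control and gives cis ester 13. Epimerisation at C3 then gives trans ester 14. Compared with building the ring by C–O closure, this makes the C–C bond and the C2 stereocentre in one step from an achiral precursor.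

**12 from 11 from 8, and back to 1.** The diazo group comes from diazo transfer to arylacetate 11. The arylacetate comes from palladium coupling of aryl bromide 8 with the zinc enolate 10 of methyl bromoacetate 9. Stilbene 8 comes from a Horner–Wadsworth–Emmons reaction of aldehyde 6 with phosphonate 7. Aldehyde 6 comes from benzoate 1 by mono-etherification with 2 (giving 3), methylation (4), reduction (5) and oxidation.

## Roads not taken

**Alternative 1:** The cut is the C3'–C3a' bond of the lower furan, formed by contracting a chromanone. In the forward step the enantioenriched flavanone A2 is treated with the trivalent iodine oxidant PhI(OAc)2 in acidic trimethyl orthoformate; attack at C3 of the enol ether triggers a shift of the arene carbon from C4 to C3 and should give the trans ester A1 with C2' carried over. Its merits are a key step of a known type, a short path to a lower ring with a bromide at C6', and automatic trans geometry. For this target there are three weak points. First, the group that arrives on C3' is a methoxycarbonyl group, not the 3,5-dimethoxyphenyl ring, so a decarboxylative arylation at a benzylic stereocentre has to follow. Second, the 2,4-dimethoxyphenyl ring on C2 of A2 is the better migrating group, so a 2→3 aryl shift to an isoflavone competes; the same ring also favours acid-mediated opening to the chalcone, which would erode the enantiomeric purity. Third, the C6' bromide still has to be joined to the stereogenic sp3 carbon C3 of the upper ring. Alternative 1 is better in that its ring-forming step has direct precedent on the flavanone skeleton, and in the modular halide handle. The chosen plan sets against this that the C3' aryl group is present from the first step of the lower half and that the union of the halves creates no stereocentre.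

**Alternative 2:** The cut removes C3–C3a and the C2–aryl bond of the upper ring at once. In the forward step the boronate complex formed from alkenyl boronate A4 and an aryllithium carrying the 4-methoxyphenyl group reacts with aryl bromide A5 under Pd(OAc)2 and a chiral bisphosphine; 1,2-migration across the alkene should give the anti boronate A3, which is then oxidised and cyclised to the upper furan. Its merit is real: both upper stereocentres are set in one catalytic three-component step, and the upper half needs far fewer steps than the twelve used here. The weak points are the partners. A5 is flanked by two ortho alkoxy groups, A4 carries a very large β-aryl group, and direct Suzuki coupling and halide inhibition compete with the metallate shift. The later C–O closure at C2 must also proceed with defined stereochemistry. Finally, the whole lower dihydrobenzofuran must be made first by other chemistry and fitted with a vinyl boronate. In step economy for the upper half and in catalytic stereocontrol at the point of union, Alternative 2 is superior. The chosen plan sets against this a stereochemically silent union that needs no hindered palladium coupling, and a lower half that comes from a simple lactone.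

**Alternative 3:** The cut is the O1'–C2' bond of the lower furan. An asymmetric conjugate arylation on a lactone tether is meant to set C3'; after lactone opening, acid A7 is oxidised at an anode, loses CO2, and the phenol captures the C2' cation to give trans ester A6. Its merits are catalytic control of C3', thermodynamic control of C2', and a preformed lower arene, which avoids any uncertain cycloaddition. The weak point is the electrolysis: A7 contains a free phenol and two dimethoxyarenes that are oxidised more easily than a carboxylate, so arene and phenol oxidation are the expected competitors. In addition, the ester at C6' of A6 must still be turned into a bond to the upper C3 stereocentre. The chosen plan uses the same cation-capture logic at C2', but with a Brønsted acid on a lactone (step 15), where no oxidant is present. Alternative 3 is better in not depending on a new diene–ynoate pairing. The chosen plan sets against this that the arene-forming step is also the fragment union, so no further C–C bond has to be made at C3.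

Key step: step 18

Assumption 1: the enantiomer of Rh2(PTTL)4 that gives the (2S) insertion product 13 is fixed in a first screen, and the route is written for it.

Assumption 2: the transfer hydrogenation is taken to follow the usual aryl ketone rule ((R,R)-TsDPEN gives the (R)-carbinol) with Felkin-type matching, so that (3R,4R)-23 forms; if the matched pair is the other one, the (S,S)-catalyst is used, since only C3 of 23 survives the acid stage of step 15.

Step 1
Reactants: 1 methyl 4-bromo-3,5-dihydroxybenzoate; 2 4-methoxybenzyl chloride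
Product: 3 methyl 4-bromo-3-hydroxy-5-[(4-methoxybenzyl)oxy]benzoate
Conditions: 2 (1.0 equiv), K2CO3 (1.1 equiv), DMF, rt
Reagents that add atoms: none
Why: Williamson mono-etherification of a symmetric resorcinol; the hydroxyls are equivalent, so one equivalent of halide should give mainly the mono-ether, and the accompanying diol and bis-ether are separable, the diol being reusable.

Step 2
Reactants: 3 methyl 4-bromo-3-hydroxy-5-[(4-methoxybenzyl)oxy]benzoate
Product: 4 methyl 4-bromo-3-methoxy-5-[(4-methoxybenzyl)oxy]benzoate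
Conditions: MeI, K2CO3, acetone, 50 °C
Reagents that add atoms: iodomethane, CI
Why: Williamson O-methylation of the remaining phenol; it differentiates the oxygen that becomes C4–OMe from the one that becomes O1.

Step 3
Reactants: 4 methyl 4-bromo-3-methoxy-5-[(4-methoxybenzyl)oxy]benzoate
Product: 5 {4-bromo-3-methoxy-5-[(4-methoxybenzyl)oxy]phenyl}methanol
Conditions: i-Bu2AlH (2.5 equiv), CH2Cl2, −78 to 0 °C
Reagents that add atoms: none
Why: Aluminium hydride reduction of an aryl ester to the benzylic alcohol; the aryl bromide and the benzyl ether are inert to it.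

Step 4
Reactants: 5 {4-bromo-3-methoxy-5-[(4-methoxybenzyl)oxy]phenyl}methanol
Product: 6 4-bromo-3-methoxy-5-[(4-methoxybenzyl)oxy]benzaldehyde
Conditions: MnO2, CH2Cl2, rt
Reagents that add atoms: none
Why: Selective MnO2 oxidation of a benzylic alcohol, which stops at the aldehyde.

Step 5
Reactants: 6 4-bromo-3-methoxy-5-[(4-methoxybenzyl)oxy]benzaldehyde; 7 diethyl (4-methoxybenzyl)phosphonate
Product: 8 (E)-2-bromo-1-methoxy-3-[(4-methoxybenzyl)oxy]-5-(4-methoxystyryl)benzene
Conditions: KOt-Bu, THF, 0 °C to rt
Reagents that add atoms: none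
Why: Horner–Wadsworth–Emmons olefination with a benzylic phosphonate, which should give the (E)-stilbene through the reversible, anti-selective addition typical of semi-stabilised phosphonate anions.

Step 6
Reactants: 8 (E)-2-bromo-1-methoxy-3-[(4-methoxybenzyl)oxy]-5-(4-methoxystyryl)benzene; 9 methyl bromoacetate
Product: 11 methyl 2-{2-methoxy-6-[(4-methoxybenzyl)oxy]-4-[(E)-4-methoxystyryl]phenyl}acetate, via zinc enolate 10 (not isolated)
Conditions: 9, Zn, Me3SiCl (cat.), THF, rt; then 8, Pd2(dba)3 (cat.), XPhos, THF, 65 °C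
Reagents that add atoms: none
Why: Reformatsky reagent formation followed by Negishi-type α-arylation of the zinc enolate; the bulky biarylphosphine is chosen for oxidative addition into the di-ortho-alkoxy bromide, and the neutral zinc enolate spares the stilbene and the benzyl ether.

Step 7
Reactants: 11 methyl 2-{2-methoxy-6-[(4-methoxybenzyl)oxy]-4-[(E)-4-methoxystyryl]phenyl}acetate
Product: 12 methyl 2-diazo-2-{2-methoxy-6-[(4-methoxybenzyl)oxy]-4-[(E)-4-methoxystyryl]phenyl}acetate
Conditions: p-ABSA, DBU, MeCN, 0 °C to rt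
Reagents that add atoms: 4-acetamidobenzenesulfonyl azide, CC(=O)Nc1ccc(cc1)S(=O)(=O)N=[N+]=[N-]
Why: Regitz diazo transfer to an arylacetate, the standard entry to aryldiazoacetates.

Step 8
Reactants: 12 methyl 2-diazo-2-{2-methoxy-6-[(4-methoxybenzyl)oxy]-4-[(E)-4-methoxystyryl]phenyl}acetate
Product: 13 methyl (2S,3R)-4-methoxy-2-(4-methoxyphenyl)-6-[(E)-4-methoxystyryl]-2,3-dihydrobenzofuran-3-carboxylate (cis)
Conditions: Rh2(PTTL)4 (1 mol %) of the appropriate handedness for 13, toluene, −60 °C
Reagents that add atoms: none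
Why: Intramolecular 1,5 C–H insertion of a donor/acceptor rhodium carbene into the benzylic C–H bond α to the ether oxygen, the most hydridic C–H within reach; the chiral carboxylate ligands select one of the two enantiotopic benzylic hydrogens and so set C2, and the insertion is cis-selective. The trans stilbene is a poor partner for such carbenes and should not be cyclopropanated.

Step 9
Reactants: 13 methyl (2S,3R)-4-methoxy-2-(4-methoxyphenyl)-6-[(E)-4-methoxystyryl]-2,3-dihydrobenzofuran-3-carboxylate (cis)
Product: 14 methyl (2S,3S)-4-methoxy-2-(4-methoxyphenyl)-6-[(E)-4-methoxystyryl]-2,3-dihydrobenzofuran-3-carboxylate (trans)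
Conditions: NaOMe (0.5 equiv), MeOH, rt
Reagents that add atoms: none
Why: Base epimerisation through the ester enolate to the thermodynamically preferred trans isomer; C2 is not acidic and stays fixed, so C3 is set by C2, and ring opening of the enolate would be the stereoelectronically disfavoured reverse of a 5-endo closure.

Step 10
Reactants: 14 methyl (2S,3S)-4-methoxy-2-(4-methoxyphenyl)-6-[(E)-4-methoxystyryl]-2,3-dihydrobenzofuran-3-carboxylate (trans)
Product: 15 (2S,3S)-4-methoxy-2-(4-methoxyphenyl)-6-[(E)-4-methoxystyryl]-2,3-dihydrobenzofuran-3-carbaldehyde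
Conditions: i-Bu2AlH (1.1 equiv), CH2Cl2, −78 °C
Reagents that add atoms: none
Why: Partial reduction of a methyl ester through the tetrahedral aluminium hemiacetal, which is stable at low temperature; the trans aldehyde is also the thermodynamic epimer, so C3 is not at risk.

Step 11
Reactants: 15 (2S,3S)-4-methoxy-2-(4-methoxyphenyl)-6-[(E)-4-methoxystyryl]-2,3-dihydrobenzofuran-3-carbaldehyde
Product: 16 (2S,3S)-3-(2,2-dibromovinyl)-4-methoxy-2-(4-methoxyphenyl)-6-[(E)-4-methoxystyryl]-2,3-dihydrobenzofuran
Conditions: CBr4, PPh3, CH2Cl2, 0 °C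
Reagents that add atoms: tetrabromomethane, BrC(Br)(Br)Br
Why: First stage of the Corey–Fuchs reaction, a Wittig-type dibromomethylenation under essentially neutral conditions that do not enolise the aldehyde.

Step 12
Reactants: 16 (2S,3S)-3-(2,2-dibromovinyl)-4-methoxy-2-(4-methoxyphenyl)-6-[(E)-4-methoxystyryl]-2,3-dihydrobenzofuran
Product: 18 allyl 3-{(2S,3S)-4-methoxy-2-(4-methoxyphenyl)-6-[(E)-4-methoxystyryl]-2,3-dihydrobenzofuran-3-yl}prop-2-ynoate, via lithium acetylide 17 (not isolated)
Conditions: n-BuLi (2.1 equiv), THF, −78 °C; then ClCO2CH2CH=CH2, −78 to 0 °C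
Reagents that add atoms: allyl chloroformate, C=CCOC(Cl)=O
Why: Second stage of the Corey–Fuchs reaction (bromine–lithium exchange, Fritsch–Buttenberg–Wiechell shift, deprotonation), followed by C-acylation of the acetylide with a chloroformate; at −78 °C the acetylide forms much faster than the doubly benzylic C3–H is removed.

Step 13
Reactants: 19 1-(2,4-dimethoxyphenyl)ethan-1-one; 20 1-bromo-3,5-dimethoxybenzene
Product: 21 1-(2,4-dimethoxyphenyl)-2-(3,5-dimethoxyphenyl)ethan-1-one
Conditions: Pd2(dba)3 (cat.), Xantphos, NaOt-Bu, toluene, 80 °C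
Reagents that add atoms: none
Why: Palladium-catalysed α-arylation of a methyl ketone; the wide-bite-angle ligand favours mono-arylation, and the regiochemistry is unambiguous.

Step 14
Reactants: 21 1-(2,4-dimethoxyphenyl)-2-(3,5-dimethoxyphenyl)ethan-1-one; 9 methyl bromoacetate
Product: 22 methyl 4-(2,4-dimethoxyphenyl)-3-(3,5-dimethoxyphenyl)-4-oxobutanoate (racemic)
Conditions: LiN(SiMe3)2 (1.05 equiv), THF, −78 °C; then 9, −78 to 0 °C
Reagents that add atoms: none
Why: C-alkylation of a deoxybenzoin enolate with a reactive α-halo ester; a second alkylation would create a quaternary centre and is slow.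

Step 15
Reactants: 22 methyl 4-(2,4-dimethoxyphenyl)-3-(3,5-dimethoxyphenyl)-4-oxobutanoate (racemic)
Product: 24 (4R,5S)-5-(2,4-dimethoxyphenyl)-4-(3,5-dimethoxyphenyl)dihydrofuran-2(3H)-one (trans), via syn hydroxy ester 23 (not isolated)
Conditions: RuCl[(R,R)-TsDPEN](p-cymene) (2 mol %), HCO2H/Et3N (1:1), DMF, 40 °C; then CF3CO2H, CH2Cl2, 0 °C to rt
Reagents that add atoms: none
Why: Asymmetric transfer hydrogenation with dynamic kinetic resolution: the α-aryl ketone racemises through its enol in the amine-containing medium, and the catalyst reduces the (3R)-enantiomer faster (hydride anti to the 3,5-dimethoxyphenyl group), which sets C3. Acid then ionises the 2,4-dimethoxybenzylic carbinol and the ester oxygen closes the lactone by an SN1 path under thermodynamic control, which sets C5 trans to C4 whatever the carbinol configuration was.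

Step 16
Reactants: 24 (4R,5S)-5-(2,4-dimethoxyphenyl)-4-(3,5-dimethoxyphenyl)dihydrofuran-2(3H)-one (trans)
Product: 25 (4R,5S)-3-acetyl-5-(2,4-dimethoxyphenyl)-4-(3,5-dimethoxyphenyl)dihydrofuran-2(3H)-one (C3 epimers and enol)
Conditions: LiN(i-Pr)2 (1.1 equiv), THF, −78 °C; then MeC(O)N(OMe)Me, −78 to −20 °C
Reagents that add atoms: N-methoxy-N-methylacetamide, CC(=O)N(C)OC
Why: Claisen-type C-acylation of the lactone enolate with a Weinreb amide; the tetrahedral adduct persists until quench, which prevents O-acylation and proton transfer, and the new C3 centre is lost again in step 17.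

Step 17
Reactants: 25 (4R,5S)-3-acetyl-5-(2,4-dimethoxyphenyl)-4-(3,5-dimethoxyphenyl)dihydrofuran-2(3H)-one (C3 epimers and enol)
Product: 27 (4S,5S)-5-(2,4-dimethoxyphenyl)-4-(3,5-dimethoxyphenyl)-2-(trimethylsilyloxy)-3-[1-(trimethylsilyloxy)vinyl]-4,5-dihydrofuran, via silyl enol ether 26 (not isolated)
Conditions: Me3SiCl, Et3N, toluene, rt; then LiN(i-Pr)2, THF, −78 °C; Me3SiCl
Reagents that add atoms: chlorotrimethylsilane, C[Si](C)(C)Cl
Why: Two-stage silylation of a β-keto ester: the amine gives the silyl enol ether of the ketone, then γ-deprotonation and O-silylation of the dienolate at the lactone oxygen give the 1-alkoxy-1,3-bis(silyloxy)diene; C4 and C5 are not acidic and keep their configuration (the descriptor at C4 changes only because the priorities change).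

Step 18
Reactants: 27 (4S,5S)-5-(2,4-dimethoxyphenyl)-4-(3,5-dimethoxyphenyl)-2-(trimethylsilyloxy)-3-[1-(trimethylsilyloxy)vinyl]-4,5-dihydrofuran; 18 allyl 3-{(2S,3S)-4-methoxy-2-(4-methoxyphenyl)-6-[(E)-4-methoxystyryl]-2,3-dihydrobenzofuran-3-yl}prop-2-ynoate
Product: 30 allyl (2S,3S)-2-(2,4-dimethoxyphenyl)-3-(3,5-dimethoxyphenyl)-4-hydroxy-6-{(2S,3S)-4-methoxy-2-(4-methoxyphenyl)-6-[(E)-4-methoxystyryl]-2,3-dihydrobenzofuran-3-yl}-2,3-dihydrobenzofuran-7-carboxylate, via cycloadduct 28 (not isolated), via aryl silyl ether 29 (not isolated)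
Conditions: 27 (2 equiv), toluene (concentrated), 130 °C, sealed tube; then CSA, wet CH2Cl2, rt
Reagents that add atoms: none
Why: The electron-rich diene 27 and the electron-poor ynoate 18 should combine in a polarity-matched, strongly asynchronous [4+2] cycloaddition (at the limit a Mukaiyama–Michael addition followed by collapse of the silyl oxocarbenium ion onto the allenoate): the unhindered CH2 terminus C5' bonds to the β-carbon C6' and the ketene acetal carbon C7a' to the ester-bearing C7'. The closest known reaction type is the Diels–Alder addition and aromatisation of open-chain 1-alkoxy-1,3-bis(silyloxy)butadienes with acetylenic esters to 2,4-dioxygenated benzoates; 27 is a cyclic, 2-substituted member of that diene class. The one ring closed is the carbocycle C3a'–C4'–C5'–C6'–C7'–C7a', formed in the six-membered cycloaddition mode and made aromatic by 1,4-loss of Me3SiOH from C7a' and C5' of 28; the acid stage then frees the C4' phenol of 29. No stereocentre is formed, and C2, C3, C2' and C3' lie outside the reacting π systems under neutral thermal conditions. The selectivity needed is regiochemical: the largest donor coefficient of 27 is on C5' and the largest acceptor coefficient of 18 on the β-carbon, which places the upper ring on C6' and the removable ester on C7'. If 28 instead expels the ring alkoxide, the acid stage recloses the furan by ionisation at the 2,4-dimethoxybenzylic C2' and capture by a flanking phenol, to the trans ring. Closure on either phenol leads to the same compound after step 19, because decarboxylation makes the two oxygens next to C3a' equivalent.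

Step 19
Reactants: 30 allyl (2S,3S)-2-(2,4-dimethoxyphenyl)-3-(3,5-dimethoxyphenyl)-4-hydroxy-6-{(2S,3S)-4-methoxy-2-(4-methoxyphenyl)-6-[(E)-4-methoxystyryl]-2,3-dihydrobenzofuran-3-yl}-2,3-dihydrobenzofuran-7-carboxylate
Product: 32 (2S,3S)-2-(2,4-dimethoxyphenyl)-3-(3,5-dimethoxyphenyl)-6-{(2S,3S)-4-methoxy-2-(4-methoxyphenyl)-6-[(E)-4-methoxystyryl]-2,3-dihydrobenzofuran-3-yl}-2,3-dihydrobenzofuran-4-ol, via carboxylic acid 31 (not isolated)
Conditions: Pd(PPh3)4 (cat.), morpholine, THF, rt; then Ag2CO3 (cat.), AcOH, DMSO, 120 °C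
Reagents that add atoms: none
Why: Tsuji–Trost deallylation cleaves the hindered ester at the allyl carbon and not at the carbonyl; the resulting acid is ortho-alkoxy, ortho-alkyl and para-hydroxy substituted, the ideal case for silver-mediated protodecarboxylation through an aryl silver species.

Step 20
Reactants: 32 (2S,3S)-2-(2,4-dimethoxyphenyl)-3-(3,5-dimethoxyphenyl)-6-{(2S,3S)-4-methoxy-2-(4-methoxyphenyl)-6-[(E)-4-methoxystyryl]-2,3-dihydrobenzofuran-3-yl}-2,3-dihydrobenzofuran-4-ol
Product: 33 (2S,3S)-2-(2,4-dihydroxyphenyl)-3-(3,5-dihydroxyphenyl)-6-{(2S,3S)-4-hydroxy-2-(4-hydroxyphenyl)-6-[(E)-4-hydroxystyryl]-2,3-dihydrobenzofuran-3-yl}-2,3-dihydrobenzofuran-4-ol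
Conditions: BBr3 (excess), CH2Cl2, −78 °C to rt; then MeOH/H2O
Reagents that add atoms: none
Why: Lewis acid cleavage of the seven aryl methyl ethers by BBr3 (bromide attacks the methyl carbon of the borylated ether); the trans dihydrobenzofuran rings are the thermodynamic isomers, so transient ionisation at C2 or C2' should return the same configuration.

## Compound list

1 | methyl 4-bromo-3,5-dihydroxybenzoate | COC(=O)c1cc(O)c(Br)c(O)c1 | starting material
2 | 4-methoxybenzyl chloride | COc1ccc(CCl)cc1 | starting material
3 | methyl 4-bromo-3-hydroxy-5-[(4-methoxybenzyl)oxy]benzoate | COC(=O)c1cc(O)c(Br)c(OCc2ccc(OC)cc2)c1 | intermediate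
4 | methyl 4-bromo-3-methoxy-5-[(4-methoxybenzyl)oxy]benzoate | COC(=O)c1cc(OC)c(Br)c(OCc2ccc(OC)cc2)c1 | intermediate
5 | {4-bromo-3-methoxy-5-[(4-methoxybenzyl)oxy]phenyl}methanol | OCc1cc(OC)c(Br)c(OCc2ccc(OC)cc2)c1 | intermediate
6 | 4-bromo-3-methoxy-5-[(4-methoxybenzyl)oxy]benzaldehyde | O=Cc1cc(OC)c(Br)c(OCc2ccc(OC)cc2)c1 | intermediate
7 | diethyl (4-methoxybenzyl)phosphonate | CCOP(=O)(Cc1ccc(OC)cc1)OCC | starting material
8 | (E)-2-bromo-1-methoxy-3-[(4-methoxybenzyl)oxy]-5-(4-methoxystyryl)benzene | COc1ccc(/C=C/c2cc(OC)c(Br)c(OCc3ccc(OC)cc3)c2)cc1 | intermediate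
9 | methyl bromoacetate | COC(=O)CBr | starting material
10 | bromo(2-methoxy-2-oxoethyl)zinc (zinc enolate of methyl acetate) | COC(=O)C[Zn]Br | intermediate (not isolated)
11 | methyl 2-{2-methoxy-6-[(4-methoxybenzyl)oxy]-4-[(E)-4-methoxystyryl]phenyl}acetate | COC(=O)Cc1c(OC)cc(/C=C/c2ccc(OC)cc2)cc1OCc1ccc(OC)cc1 | intermediate
12 | methyl 2-diazo-2-{2-methoxy-6-[(4-methoxybenzyl)oxy]-4-[(E)-4-methoxystyryl]phenyl}acetate | COC(=O)C(=[N+]=[N-])c1c(OC)cc(/C=C/c2ccc(OC)cc2)cc1OCc1ccc(OC)cc1 | intermediate
13 | methyl (2S,3R)-4-methoxy-2-(4-methoxyphenyl)-6-[(E)-4-methoxystyryl]-2,3-dihydrobenzofuran-3-carboxylate (cis) | COc1ccc(/C=C/c2cc(OC)c3c(c2)O[C@H](c2ccc(OC)cc2)[C@@H]3C(=O)OC)cc1 | intermediate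
14 | methyl (2S,3S)-4-methoxy-2-(4-methoxyphenyl)-6-[(E)-4-methoxystyryl]-2,3-dihydrobenzofuran-3-carboxylate (trans) | COc1ccc(/C=C/c2cc(OC)c3c(c2)O[C@H](c2ccc(OC)cc2)[C@H]3C(=O)OC)cc1 | intermediate
15 | (2S,3S)-4-methoxy-2-(4-methoxyphenyl)-6-[(E)-4-methoxystyryl]-2,3-dihydrobenzofuran-3-carbaldehyde | COc1ccc(/C=C/c2cc(OC)c3c(c2)O[C@H](c2ccc(OC)cc2)[C@H]3C=O)cc1 | intermediate
16 | (2S,3S)-3-(2,2-dibromovinyl)-4-methoxy-2-(4-methoxyphenyl)-6-[(E)-4-methoxystyryl]-2,3-dihydrobenzofuran | COc1ccc(/C=C/c2cc(OC)c3c(c2)O[C@H](c2ccc(OC)cc2)[C@H]3C=C(Br)Br)cc1 | intermediate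
17 | lithium acetylide of (2S,3S)-3-ethynyl-4-methoxy-2-(4-methoxyphenyl)-6-[(E)-4-methoxystyryl]-2,3-dihydrobenzofuran | COc1ccc(/C=C/c2cc(OC)c3c(c2)O[C@H](c2ccc(OC)cc2)[C@H]3C#C[Li])cc1 | intermediate (not isolated)
18 | allyl 3-{(2S,3S)-4-methoxy-2-(4-methoxyphenyl)-6-[(E)-4-methoxystyryl]-2,3-dihydrobenzofuran-3-yl}prop-2-ynoate | COc1ccc(/C=C/c2cc(OC)c3c(c2)O[C@H](c2ccc(OC)cc2)[C@H]3C#CC(=O)OCC=C)cc1 | intermediate
19 | 1-(2,4-dimethoxyphenyl)ethan-1-one | CC(=O)c1ccc(OC)cc1OC | starting material
20 | 1-bromo-3,5-dimethoxybenzene | COc1cc(Br)cc(OC)c1 | starting material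
21 | 1-(2,4-dimethoxyphenyl)-2-(3,5-dimethoxyphenyl)ethan-1-one | COc1ccc(C(=O)Cc2cc(OC)cc(OC)c2)c(OC)c1 | intermediate
22 | methyl 4-(2,4-dimethoxyphenyl)-3-(3,5-dimethoxyphenyl)-4-oxobutanoate (racemic) | COC(=O)CC(c1cc(OC)cc(OC)c1)C(=O)c1ccc(OC)cc1OC | intermediate
23 | methyl (3R,4R)-4-(2,4-dimethoxyphenyl)-3-(3,5-dimethoxyphenyl)-4-hydroxybutanoate (syn) | COC(=O)C[C@H](c1cc(OC)cc(OC)c1)[C@@H](O)c1ccc(OC)cc1OC | intermediate (not isolated)
24 | (4R,5S)-5-(2,4-dimethoxyphenyl)-4-(3,5-dimethoxyphenyl)dihydrofuran-2(3H)-one (trans) | O=C1O[C@H](c2ccc(OC)cc2OC)[C@@H](c2cc(OC)cc(OC)c2)C1 | intermediate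
25 | (4R,5S)-3-acetyl-5-(2,4-dimethoxyphenyl)-4-(3,5-dimethoxyphenyl)dihydrofuran-2(3H)-one (C3 epimers and enol) | CC(=O)C1C(=O)O[C@H](c2ccc(OC)cc2OC)[C@H]1c1cc(OC)cc(OC)c1 | intermediate
26 | (4S,5S)-5-(2,4-dimethoxyphenyl)-4-(3,5-dimethoxyphenyl)-3-[1-(trimethylsilyloxy)ethylidene]dihydrofuran-2(3H)-one | CC(O[Si](C)(C)C)=C1C(=O)O[C@H](c2ccc(OC)cc2OC)[C@H]1c1cc(OC)cc(OC)c1 | intermediate (not isolated)
27 | (4S,5S)-5-(2,4-dimethoxyphenyl)-4-(3,5-dimethoxyphenyl)-2-(trimethylsilyloxy)-3-[1-(trimethylsilyloxy)vinyl]-4,5-dihydrofuran | C=C(O[Si](C)(C)C)C1=C(O[Si](C)(C)C)O[C@H](c2ccc(OC)cc2OC)[C@H]1c1cc(OC)cc(OC)c1 | intermediate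
28 | cycloadduct: allyl (2S,3S)-2-(2,4-dimethoxyphenyl)-3-(3,5-dimethoxyphenyl)-4,7a-bis(trimethylsilyloxy)-6-[upper (2S,3S)-dihydrobenzofuran-3-yl]-2,3,5,7a-tetrahydrobenzofuran-7-carboxylate (C7a unassigned) | COc1ccc(/C=C/c2cc(OC)c3c(c2)O[C@H](c2ccc(OC)cc2)[C@H]3C2=C(C(=O)OCC=C)C3(O[Si](C)(C)C)O[C@H](c4ccc(OC)cc4OC)[C@@H](c4cc(OC)cc(OC)c4)C3=C(O[Si](C)(C)C)C2)cc1 | intermediate (not isolated)
29 | allyl (2S,3S)-2-(2,4-dimethoxyphenyl)-3-(3,5-dimethoxyphenyl)-6-{(2S,3S)-4-methoxy-2-(4-methoxyphenyl)-6-[(E)-4-methoxystyryl]-2,3-dihydrobenzofuran-3-yl}-4-(trimethylsilyloxy)-2,3-dihydrobenzofuran-7-carboxylate | COc1ccc(/C=C/c2cc(OC)c3c(c2)O[C@H](c2ccc(OC)cc2)[C@H]3c2cc(O[Si](C)(C)C)c3c(c2C(=O)OCC=C)O[C@H](c2ccc(OC)cc2OC)[C@H]3c2cc(OC)cc(OC)c2)cc1 | intermediate (not isolated)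
30 | allyl (2S,3S)-2-(2,4-dimethoxyphenyl)-3-(3,5-dimethoxyphenyl)-4-hydroxy-6-{(2S,3S)-4-methoxy-2-(4-methoxyphenyl)-6-[(E)-4-methoxystyryl]-2,3-dihydrobenzofuran-3-yl}-2,3-dihydrobenzofuran-7-carboxylate | COc1ccc(/C=C/c2cc(OC)c3c(c2)O[C@H](c2ccc(OC)cc2)[C@H]3c2cc(O)c3c(c2C(=O)OCC=C)O[C@H](c2ccc(OC)cc2OC)[C@H]3c2cc(OC)cc(OC)c2)cc1 | intermediate
31 | (2S,3S)-2-(2,4-dimethoxyphenyl)-3-(3,5-dimethoxyphenyl)-4-hydroxy-6-{(2S,3S)-4-methoxy-2-(4-methoxyphenyl)-6-[(E)-4-methoxystyryl]-2,3-dihydrobenzofuran-3-yl}-2,3-dihydrobenzofuran-7-carboxylic acid | COc1ccc(/C=C/c2cc(OC)c3c(c2)O[C@H](c2ccc(OC)cc2)[C@H]3c2cc(O)c3c(c2C(=O)O)O[C@H](c2ccc(OC)cc2OC)[C@H]3c2cc(OC)cc(OC)c2)cc1 | intermediate (not isolated)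
32 | (2S,3S)-2-(2,4-dimethoxyphenyl)-3-(3,5-dimethoxyphenyl)-6-{(2S,3S)-4-methoxy-2-(4-methoxyphenyl)-6-[(E)-4-methoxystyryl]-2,3-dihydrobenzofuran-3-yl}-2,3-dihydrobenzofuran-4-ol | COc1ccc(/C=C/c2cc(OC)c3c(c2)O[C@H](c2ccc(OC)cc2)[C@H]3c2cc(O)c3c(c2)O[C@H](c2ccc(OC)cc2OC)[C@H]3c2cc(OC)cc(OC)c2)cc1 | intermediate
33 | (2S,3S)-2-(2,4-dihydroxyphenyl)-3-(3,5-dihydroxyphenyl)-6-{(2S,3S)-4-hydroxy-2-(4-hydroxyphenyl)-6-[(E)-4-hydroxystyryl]-2,3-dihydrobenzofuran-3-yl}-2,3-dihydrobenzofuran-4-ol | Oc1ccc(/C=C/c2cc(O)c3c(c2)O[C@H](c2ccc(O)cc2)[C@H]3c2cc(O)c3c(c2)O[C@H](c2ccc(O)cc2O)[C@H]3c2cc(O)cc(O)c2)cc1 | target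

## Step count and least certain steps

Total step count: 20. Longest linear sequence: 15 steps (steps 1–12, then 18–20); the lower half needs steps 13–17.

**Key step, step 18.** The most likely failure is that cycloaddition is too slow. The β-carbon of 18 carries a branched, doubly benzylic substituent and the ketene acetal end of 27 is tetrasubstituted, so thermal desilylation or decomposition of 27 may outrun C–C bond formation. A second uncertainty is ring opening during aromatisation followed by unselective reclosure; as explained in the step, this does not change what step 19 delivers.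

The fallback builds the arene from an open-chain diene of the long-established 1-methoxy-1,3-bis(silyloxy) type and closes the furan afterwards. It sets out from hydroxy ester 23, taken from step 15 before the acid stage.
- Silylation (t-BuMe2SiOTf, 2,6-lutidine) gives methyl (3R,4R)-4-(tert-butyldimethylsilyloxy)-4-(2,4-dimethoxyphenyl)-3-(3,5-dimethoxyphenyl)butanoate F1.
- C-acetylation under the conditions of step 16 gives the 2-acetyl ester F2.
- Two-stage silylation as in step 17 gives the open-chain diene F3, whose ketene acetal end is less encumbered than that of 27.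
- Heating F3 with 18, then mild desilylation, should give the allyl 2,4-dihydroxybenzoate F4 after loss of methanol.
- The conditions of step 19 remove the allyl ester and the carboxyl group to give the resorcinol F5, whose two hydroxyls are equivalent.
- CSA in CH2Cl2 ionises the 2,4-dimethoxybenzylic silyl ether, either phenol closes the trans furan, and the route is rejoined at 32.

**Step 15.** The dynamic resolution may fail in two ways: racemisation of 22 may be slower than reduction, or the hindered, electron-rich ketone may be reduced too slowly; either lowers the enantiomeric purity at C3. In the acid stage, loss of a proton from C3 of the benzylic cation and reprotonation would erode the same centre, so that stage is kept cold and short.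

The fallback separates reduction from stereocontrol. From 22, NaBH4 reduction and the same acid closure give the racemic trans lactone F6. Opening with (S)-1-phenylethylamine and AlMe3 gives diastereomeric hydroxy amides, from which the (3R,4S)-hydroxy amide F7 is separated. Brief treatment with CF3CO2H recloses it, with loss of the amine, and returns the route at 24.

**Step 8.** Both ortho positions of the carbene-bearing arene are substituted, which twists the arene out of conjugation with the carbene. This may lower enantio- and cis/trans control, and some insertion into the methoxy C–H bonds may compete.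

The fallback gives up catalyst control and resolves instead. From 12, Rh2(OAc)4 in CH2Cl2 gives the racemic cis ester F8. NaOMe in MeOH converts it into the racemic trans ester F9. Preparative chromatography on a chiral stationary phase returns the route at 14.

**Step 20.** The risk is Lewis-acid ionisation of the C2'–O1' bond, whose 2,4-dioxygenated aryl group stabilises the cation, followed by Friedel–Crafts oligomerisation, together with cationic dimerisation of the stilbene.

The fallback changes the mode of cleavage from electrophilic to nucleophilic. From 32, sodium ethanethiolate in DMF at 140 °C attacks the methyl carbons by SN2 under basic conditions, in which the benzylic ethers cannot ionise, and gives 33 directly; no new compound is involved.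

## Further compounds

F1 | step 18 | methyl (3R,4R)-4-(tert-butyldimethylsilyloxy)-4-(2,4-dimethoxyphenyl)-3-(3,5-dimethoxyphenyl)butanoate | COC(=O)C[C@H](c1cc(OC)cc(OC)c1)[C@@H](O[Si](C)(C)C(C)(C)C)c1ccc(OC)cc1OC
F2 | step 18 | methyl (3R,4R)-2-acetyl-4-(tert-butyldimethylsilyloxy)-4-(2,4-dimethoxyphenyl)-3-(3,5-dimethoxyphenyl)butanoate (C2 epimers) | COC(=O)C(C(C)=O)[C@H](c1cc(OC)cc(OC)c1)[C@@H](O[Si](C)(C)C(C)(C)C)c1ccc(OC)cc1OC
F3 | step 18 | 2-[(1S,2R)-2-(tert-butyldimethylsilyloxy)-2-(2,4-dimethoxyphenyl)-1-(3,5-dimethoxyphenyl)ethyl]-1-methoxy-1,3-bis(trimethylsilyloxy)buta-1,3-diene | C=C(O[Si](C)(C)C)C(=C(OC)O[Si](C)(C)C)[C@H](c1cc(OC)cc(OC)c1)[C@@H](O[Si](C)(C)C(C)(C)C)c1ccc(OC)cc1OC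
F4 | step 18 | allyl 3-[(1S,2R)-2-(tert-butyldimethylsilyloxy)-2-(2,4-dimethoxyphenyl)-1-(3,5-dimethoxyphenyl)ethyl]-2,4-dihydroxy-6-{(2S,3S)-4-methoxy-2-(4-methoxyphenyl)-6-[(E)-4-methoxystyryl]-2,3-dihydrobenzofuran-3-yl}benzoate | COc1ccc(/C=C/c2cc(OC)c3c(c2)O[C@H](c2ccc(OC)cc2)[C@H]3c2cc(O)c(c(O)c2C(=O)OCC=C)[C@H](c2cc(OC)cc(OC)c2)[C@@H](O[Si](C)(C)C(C)(C)C)c2ccc(OC)cc2OC)cc1
F5 | step 18 | 2-[(1S,2R)-2-(tert-butyldimethylsilyloxy)-2-(2,4-dimethoxyphenyl)-1-(3,5-dimethoxyphenyl)ethyl]-5-{(2S,3S)-4-methoxy-2-(4-methoxyphenyl)-6-[(E)-4-methoxystyryl]-2,3-dihydrobenzofuran-3-yl}benzene-1,3-diol | COc1ccc(/C=C/c2cc(OC)c3c(c2)O[C@H](c2ccc(OC)cc2)[C@H]3c2cc(O)c(c(O)c2)[C@H](c2cc(OC)cc(OC)c2)[C@@H](O[Si](C)(C)C(C)(C)C)c2ccc(OC)cc2OC)cc1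
F6 | step 15 | racemic trans-5-(2,4-dimethoxyphenyl)-4-(3,5-dimethoxyphenyl)dihydrofuran-2(3H)-one (both enantiomers) | O=C1O[C@H](c2ccc(OC)cc2OC)[C@@H](c2cc(OC)cc(OC)c2)C1.O=C1O[C@@H](c2ccc(OC)cc2OC)[C@H](c2cc(OC)cc(OC)c2)C1
F7 | step 15 | (3R,4S)-4-(2,4-dimethoxyphenyl)-3-(3,5-dimethoxyphenyl)-4-hydroxy-N-[(S)-1-phenylethyl]butanamide | C[C@H](NC(=O)C[C@H](c1cc(OC)cc(OC)c1)[C@H](O)c1ccc(OC)cc1OC)c1ccccc1
F8 | step 8 | racemic cis methyl 4-methoxy-2-(4-methoxyphenyl)-6-[(E)-4-methoxystyryl]-2,3-dihydrobenzofuran-3-carboxylate (both enantiomers) | COc1ccc(/C=C/c2cc(OC)c3c(c2)O[C@H](c2ccc(OC)cc2)[C@@H]3C(=O)OC)cc1.COc1ccc(/C=C/c2cc(OC)c3c(c2)O[C@@H](c2ccc(OC)cc2)[C@H]3C(=O)OC)cc1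
F9 | step 8 | racemic trans methyl 4-methoxy-2-(4-methoxyphenyl)-6-[(E)-4-methoxystyryl]-2,3-dihydrobenzofuran-3-carboxylate (both enantiomers) | COc1ccc(/C=C/c2cc(OC)c3c(c2)O[C@H](c2ccc(OC)cc2)[C@H]3C(=O)OC)cc1.COc1ccc(/C=C/c2cc(OC)c3c(c2)O[C@@H](c2ccc(OC)cc2)[C@@H]3C(=O)OC)cc1
F0 | step 20 | none | none
A1 | alternative 1 | methyl (2S,3S)-6-bromo-2-(2,4-dimethoxyphenyl)-4-methoxy-2,3-dihydrobenzofuran-3-carboxylate (trans) | Brc1cc(OC)c2c(c1)O[C@H](c1ccc(OC)cc1OC)[C@H]2C(=O)OC
A2 | alternative 1 | (2S)-7-bromo-2-(2,4-dimethoxyphenyl)-5-methoxychroman-4-one | COc1cc(Br)cc2O[C@H](c3ccc(OC)cc3OC)CC(=O)c12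
A3 | alternative 2 | anti pinacol boronate 2-{1-(4-methoxyphenyl)-2-[2-methoxy-4-(methoxycarbonyl)-6-(methoxymethoxy)phenyl]-2-[(2S,3S)-2-(2,4-dimethoxyphenyl)-3-(3,5-dimethoxyphenyl)-4-methoxy-2,3-dihydrobenzofuran-6-yl]ethyl}-4,4,5,5-tetramethyl-1,3,2-dioxaborolane (configuration as in the SMILES) | CC1(C)OB(OC1(C)C)[C@H](c1ccc(OC)cc1)[C@H](c1c(OC)cc(C(=O)OC)cc1OCOC)c1cc(OC)c2c(c1)O[C@H](c1ccc(OC)cc1OC)[C@H]2c1cc(OC)cc(OC)c1
A4 | alternative 2 | 2-[(E)-2-{(2S,3S)-2-(2,4-dimethoxyphenyl)-3-(3,5-dimethoxyphenyl)-4-methoxy-2,3-dihydrobenzofuran-6-yl}vinyl]-4,4,5,5-tetramethyl-1,3,2-dioxaborolane | CC1(C)OB(OC1(C)C)/C=C/c1cc(OC)c2c(c1)O[C@H](c1ccc(OC)cc1OC)[C@H]2c1cc(OC)cc(OC)c1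
A5 | alternative 2 | methyl 4-bromo-3-methoxy-5-(methoxymethoxy)benzoate | COC(=O)c1cc(OC)c(Br)c(OCOC)c1
A6 | alternative 3 | methyl (2S,3S)-2-(2,4-dimethoxyphenyl)-3-(3,5-dimethoxyphenyl)-4-methoxy-2,3-dihydrobenzofuran-6-carboxylate | COC(=O)c1cc(OC)c2c(c1)O[C@H](c1ccc(OC)cc1OC)[C@H]2c1cc(OC)cc(OC)c1
A7 | alternative 3 | (3S)-2-(2,4-dimethoxyphenyl)-3-(3,5-dimethoxyphenyl)-3-[2-hydroxy-6-methoxy-4-(methoxycarbonyl)phenyl]propanoic acid (C2 unassigned) | COC(=O)c1cc(O)c(c(OC)c1)[C@H](c1cc(OC)cc(OC)c1)C(C(=O)O)c1ccc(OC)cc1OC
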